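In larch the apparent first-order constant, read from the product, fell further than in elm: from 0.0206 h⁻¹ to 0.0101 h⁻¹, against 0.0215 h⁻¹ to 0.0146 h⁻¹. I took these from the readings below.

| flask | substrate | reagent | free catalyst | remark | time |
|---|---|---|---|---|---|
| larch | 0.25 M | 0.325 M | 0.50 mM | run made earlier |  |
| maple | 0.25 M | 0.325 M | 0.34 mM | run made earlier |  |
| cedar | 0.25 M | 0.325 M | 0.75 mM | run made earlier |  |
| elm | 0.25 M | 0.49 M | 0.50 mM | run made earlier |  |
| dawn | 0.25 M | 0.325 M (fed, over 12.5 h) | 0.50 mM | all but reagent at the start; reagent goes in evenly over 12.5 h, the run ends at 25 h | 25 h |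
| winter | 0.25 M | 0.325 M | 0.50 mM | a single well-mixed tank run continuously and read at steady state, 25 h in it on average |  |
| dusk | 0.25 M | 0.325 M | 0.50 mM | everything together in a closed stirred flask, run for 25 h | 25 h |
| autumn | 0.25 M (fed, over 12.5 h) | 0.325 M | 0.50 mM | a stirred flask in which substrate is dosed at a steady rate over 12.5 h without added volume, worked up at 25 h | 25 h |

| run | time / h | product / % | substrate / % |
|---|---|---|---|
| larch | 3.00 | 6.0 | 94.7 |
| larch | 8.00 | 12.9 | 86.6 |
| larch | 15.0 | 20.2 | 78.8 |
| larch | 25.0 | 27.9 | 71.9 |
| maple | 2.00 | 3.4 | 97.3 |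
| maple | 5.00 | 5.9 | 92.8 |
| maple | 10.0 | 10.6 | 88.8 |
| maple | 25.0 | 20.9 | 80.1 |
| cedar | 2.00 | 5.9 | 94.5 |
| cedar | 5.00 | 13.1 | 87.2 |
| cedar | 10.0 | 22.0 | 76.8 |
| cedar | 25.0 | 38.3 | 61.4 |
| elm | 2.00 | 4.3 | 94.7 |
| elm | 5.00 | 10.2 | 89.3 |
| elm | 10.0 | 18.3 | 81.1 |
| elm | 25.0 | 34.4 | 65.7 |

(scatter of a reading: 0.5 percentage points)

- the stated concentrations are those of everything mixed, before any reaction; amounts are the same in each set-up
- the analysis behind the earlier runs scatters by 0.5 percentage points, standard deviation
- the feed brings no volume worth counting
- the earlier runs were made in a closed, stirred flask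

* the set-up with the highest amount of product at the outlet or at the end, in percent of the substrate put in ("none" if the first two lie within 2 percentage points) (dawn / winter / dusk / autumn / none)
* amount of product at the outlet or at the end, in percent of the substrate put in, dawn
* amount of product at the outlet or at the end, in percent of the substrate put in, winter
* amount of product at the outlet or at the end, in percent of the substrate put in, dusk
* amount of product at the outlet or at the end, in percent of the substrate put in, autumn

Larch still held 78.5% of its reagent at 25.0 h, so I read the fall as dying catalyst. Between the mid-times of those readings, catalyst life read 26.1 h in larch and 38.9 h in elm. That ratio, 1.49, sat near the reagent ratio, 1.51. So I took life as proportional to reagent, as a reading with its scatter.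

I called 0.538 the reach: early constant times life, the logarithm of substrate left that one catalyst charge can remove over its whole life.

Dusk, with everything in from the start:

product = 1 − exp(−reach × (1 − exp(−time/life))) = 28.2%

Dawn's reagent climbs evenly during the feed, so I took life there as 13.0 h, half the life above:

during the feed: 0.166
after it: 0.0785
product = 21.7%

So leave the reagent in with the catalyst from the start. The forecast gave 28% for dusk, 23% for dawn, 20.5% for winter and 20% for autumn, with dusk best, saying "low early reagent wastes the young catalyst"; my dawn lay lower.

The flasks gave 27.7% in dusk, 17.5% in dawn, 20.1% in winter and 21.3% in autumn, so dusk was best.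

    reagent + free catalyst ⇌ catalyst intermediate A (K = 5.44 M⁻¹, k = 177 M⁻¹ h⁻¹)
    catalyst intermediate A ⇌ catalyst intermediate B (K = 0.392, k = 417 h⁻¹)
    substrate + catalyst intermediate B ⇌ catalyst intermediate C (K = 2.80 M⁻¹, k = 7080 M⁻¹ h⁻¹)
    catalyst intermediate C ⇌ catalyst intermediate D (K = 0.340, k = 117 h⁻¹)
    catalyst intermediate D → free catalyst + product (k = 8950 h⁻¹)
    free catalyst → spent catalyst (k = 0.101 h⁻¹)

Dawn came in below my figure. At 12.5 h it held 9.40% of product, where my feed term gives 15.3%. The reach of dusk gives 41.6% as its long limit, and at 250 h dusk stood at 38.6%. The neighbour was dawn with 0.081 M of reagent. Life shortened in proportion makes its reach 0.0670, which is 6.48% of product. That flask gave 5.36%.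

The data are simulated for an exercise; scatter was added.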